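**Retrosynthetic overview**

1. The last C–C bond (C7–C11) and the free 8α-hydroxyl arise together from trans-diaxial opening of a 7α,8α-epoxide by an isopropenylcopper reagent; the 9α-angelate and the 2α-acetate are put on before that, each on the only free hydroxyl present.
2. The C7–C8 alkene and the 9α-oxygen trace back (Shapiro reaction, enolate hydroxylation, dissolving-metal reduction that sets the trans ring fusion at C10) to the trinor-eremophil-9-en-8-one 12.
3. Ring B of 12 is closed on ring A by forming the C5–C6 bond in a 6π-electrocyclization of the trienolate of vinyl ketone 9. The enabling feature is the oxygen on C8 of ring B: at the ketone level, C6=C7–C8(O−)=C9–C10=C5 is an oxido-hexatriene ending at C6 and at ring-A carbon C5, and the C4 methyl next to C5 steers the new quaternary centre.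
4. Vinyl ketone 9 comes from ring-A enol triflate 7 (C9 and C8 by zinc-enolate cross-coupling, C7 and C6 by vinyl Grignard addition); 7 comes from (S)-carvone by Criegee excision of the isopropenyl group (C2 oxygen) and anti cuprate addition (C4 methyl).
5. Order of ring formation: ring A is the carvone ring; ring B is formed second, in the key step.

Key step: step 7

Remark: eremophilane numbering is used for the target and all intermediates (ring A: C1, C2, C3, C4, C5, C10; ring B: C5, C6, C7, C8, C9, C10; C14 and C15 are the methyls on C5 and C4; C11 to C13 are the isopropenyl carbons); β is the face that carries the C5 methyl, α the opposite face.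

**Route**

Step 1
Reactants: 1 (S)-(+)-carvone
Product: 3 (5S)-5-acetoxy-2-methylcyclohex-2-en-1-one, via methoxy hydroperoxide 2 (not isolated)
Conditions: O3, CH2Cl2/MeOH, −78 °C; then Ac2O, Et3N, DMAP (cat.), CH2Cl2, 0 °C to rt
Reagents that add atoms: ozone, [O-][O+]=O; methanol, CO
Why: Ozonolysis in methanol cleaves only the electron-rich 1,1-disubstituted alkene to the α-methoxy hydroperoxide, and Criegee rearrangement of its peracetate moves the ring carbon to oxygen with retention, so that the (S) centre of carvone becomes the acetoxy-bearing future C2 (ring oxygen from ozone, carbonyl oxygen from the methoxy group, acetyl carbons from the old isopropenyl group).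

Step 2
Reactants: 3 (5S)-5-acetoxy-2-methylcyclohex-2-en-1-one
Product: 4 (5S)-5-hydroxy-2-methylcyclohex-2-en-1-one
Conditions: K2CO3 (0.2 equiv), MeOH, 0 °C
Reagents that add atoms: none
Why: Carbonate-catalysed transesterification (methanolysis) removes the acetate without touching the stereocentre, the low temperature holding back E1cB loss of the β-oxygen.

Step 3
Reactants: 4 (5S)-5-hydroxy-2-methylcyclohex-2-en-1-one
Product: 5 (5S)-5-(tert-butyldimethylsilyloxy)-2-methylcyclohex-2-en-1-one
Conditions: TBSCl, imidazole, CH2Cl2, 0 °C to rt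
Reagents that add atoms: tert-butyldimethylsilyl chloride, CC(C)(C)[Si](C)(C)Cl
Why: Imidazole-promoted O-silylation of the secondary alcohol gives a silyl ether that tolerates the organometallic, enolate and dissolving-metal steps ahead.

Step 4
Reactants: 5 (5S)-5-(tert-butyldimethylsilyloxy)-2-methylcyclohex-2-en-1-one
Product: 7 (3S,5S)-5-(tert-butyldimethylsilyloxy)-2,3-dimethylcyclohex-1-en-1-yl trifluoromethanesulfonate, via lithium enolate 6 (not isolated)
Conditions: Me2CuLi (from MeLi and CuI), Et2O, −78 to −40 °C; then N-(5-chloro-2-pyridyl)bis(trifluoromethanesulfonimide), THF, −78 to 0 °C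
Reagents that add atoms: lithium dimethylcuprate, [Li+].C[Cu-]C; N-(5-chloro-2-pyridyl)bis(trifluoromethanesulfonimide), Clc1ccc(nc1)N(S(=O)(=O)C(F)(F)F)S(=O)(=O)C(F)(F)F
Why: Conjugate addition of the cuprate to the enone takes place anti to the silyloxy group (trans-3,5 product), which sets C4 as the β-methyl centre, and the regiodefined enolate is trapped on oxygen by the triflimide to give the tetrasubstituted enol triflate.

Step 5
Reactants: 7 (3S,5S)-5-(tert-butyldimethylsilyloxy)-2,3-dimethylcyclohex-1-en-1-yl trifluoromethanesulfonate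
Product: 8 2-[(3S,5S)-5-(tert-butyldimethylsilyloxy)-2,3-dimethylcyclohex-1-en-1-yl]-N-methoxy-N-methylacetamide
Conditions: BrZnCH2C(O)N(OMe)Me (from BrCH2C(O)N(OMe)Me and Zn dust, THF), Pd2(dba)3 (cat.), XPhos (cat.), THF, 60 °C
Reagents that add atoms: bromozinc enolate of N-methoxy-N-methylacetamide, CON(C)C(=O)C[Zn]Br (made from 2-bromo-N-methoxy-N-methylacetamide, CON(C)C(=O)CBr, and Zn)
Why: Negishi-type cross-coupling of an alkenyl triflate with a Reformatsky reagent (zinc amide enolate) forms the C10–C9 bond under neutral conditions and creates no stereocentre.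

Step 6
Reactants: 8 2-[(3S,5S)-5-(tert-butyldimethylsilyloxy)-2,3-dimethylcyclohex-1-en-1-yl]-N-methoxy-N-methylacetamide
Product: 9 1-[(3S,5S)-5-(tert-butyldimethylsilyloxy)-2,3-dimethylcyclohex-1-en-1-yl]but-3-en-2-one
Conditions: CH2=CHMgBr, THF, −78 to 0 °C; poured into cold 1 M HCl; crude 9 used at once
Reagents that add atoms: vinylmagnesium bromide, C=C[Mg]Br
Why: Weinreb ketone synthesis: the magnesium chelate of the tetrahedral adduct is stable until the acidic quench, so a single vinyl group is delivered and the β,γ-unsaturated vinyl ketone is released only on work-up.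

Step 7
Reactants: 9 1-[(3S,5S)-5-(tert-butyldimethylsilyloxy)-2,3-dimethylcyclohex-1-en-1-yl]but-3-en-2-one
Product: 12 2α-(tert-butyldimethylsilyloxy)-11,12,13-trinoreremophil-9-en-8-one, via lithium trienolate 10 (not isolated), via lithium dienolate 11 (not isolated)
Conditions: LDA (1.1 equiv), THF (high dilution), −78 °C, slow addition of 9 to the base; then warm to 25 °C; AcOH, −78 °C
Reagents that add atoms: none
Why: Proposed new method: LDA removes one of the doubly activated C9 protons (allylic and α to the ketone) to give the cross-conjugated (E)-trienolate 10, in which C6=C7–C8(OLi)=C9–C10=C5 is a 3-oxido-1,3,5-hexatriene; on warming this should close by a thermal disrotatory 6π-electrocyclization that makes the C5–C6 σ-bond (in polar terms, attack of the dienolate γ-carbon C5 on the terminal carbon C6 of the vinyl ketone resonance form) and gives dienolate 11, which is protonated at C7 to the conjugated enone. The closest known reaction type is the oxyanion-accelerated 6π-electrocyclization of oxido-hexatrienes (dienyl ketone enolates) to cyclohexenones, together with thermal triene electrocyclizations that create quaternary carbons; what is new is the formation of the trienolate by simple enolization and its closure onto a fully substituted terminus. Ring B is the only ring closed, in the 6π-electrocyclic mode, all six ring atoms being the triene carbons. The only new stereocentre, quaternary C5, is controlled by the C4 methyl: A(1,2) strain with the C5 methyl holds it pseudoaxial on the β-face of the ring-A alkene, so C6 bonds to the α-face and the two methyls end up cis. The step needs the (E)-enolate (vinyl group cis to C10), which the cyclic deprotonation transition state of LDA in THF favours when the group on the carbonyl is as small as vinyl, and it needs ring closure to outrun Michael oligomerization and a [1,7]-hydrogen shift from the C5 methyl, for which inverse addition at −78 °C, high dilution and the anionic acceleration are relied on.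

Step 8
Reactants: 12 2α-(tert-butyldimethylsilyloxy)-11,12,13-trinoreremophil-9-en-8-one
Product: 14 2α-(tert-butyldimethylsilyloxy)-9α-hydroxy-11,12,13-trinor-10αH-eremophilan-8-one, via lithium enolate 13 (not isolated)
Conditions: Li, NH3(l)/THF, t-BuOH (1 equiv), −78 °C; NH3 evaporated; then 2-(phenylsulfonyl)-3-phenyloxaziridine, THF, −78 °C; aq. NH4Cl
Reagents that add atoms: 2-(phenylsulfonyl)-3-phenyloxaziridine, O=S(=O)(N1OC1c1ccccc1)c1ccccc1
Why: Dissolving-metal reduction of the enone protonates C10 axially to give the trans-fused lithium enolate with the double bond fixed at C8–C9, and electrophilic hydroxylation of this enolate by the N-sulfonyloxaziridine takes place on the α-face, away from the syn-axial C5 methyl, to give the equatorial 9α-alcohol.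

Step 9
Reactants: 14 2α-(tert-butyldimethylsilyloxy)-9α-hydroxy-11,12,13-trinor-10αH-eremophilan-8-one
Product: 15 2,4,6-triisopropylbenzenesulfonylhydrazone of 14
Conditions: 2,4,6-triisopropylbenzenesulfonyl hydrazide, THF, rt
Reagents that add atoms: 2,4,6-triisopropylbenzenesulfonyl hydrazide, CC(C)c1cc(C(C)C)c(S(=O)(=O)NN)c(C(C)C)c1
Why: Condensation of the ketone with the sulfonyl hydrazide gives the hydrazone, with the sulfonamide nitrogen anti to the more substituted C9.

Step 10
Reactants: 15 2,4,6-triisopropylbenzenesulfonylhydrazone of 14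
Product: 17 2α-(tert-butyldimethylsilyloxy)-11,12,13-trinor-10αH-eremophil-7-en-9α-ol, via vinyllithium 16 (not isolated)
Conditions: n-BuLi (3.5 equiv), THF, −78 to 0 °C; then H2O
Reagents that add atoms: none
Why: Shapiro reaction: after deprotonation of O–H and N–H, the third equivalent of base removes a C7 proton syn to the sulfonamide, loss of sulfinate and nitrogen gives the C8 vinyllithium, and protonation gives the C7–C8 alkene without touching C9 or C10.

Step 11
Reactants: 17 2α-(tert-butyldimethylsilyloxy)-11,12,13-trinor-10αH-eremophil-7-en-9α-ol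
Product: 18 2α-(tert-butyldimethylsilyloxy)-11,12,13-trinor-10αH-eremophil-7-en-9α-yl angelate
Conditions: angelic acid, 2,4,6-trichlorobenzoyl chloride, Et3N, toluene, rt; then 17, toluene, 80 °C
Reagents that add atoms: angelic acid, C/C=C(/C)C(=O)O
Why: Yamaguchi esterification through the mixed anhydride: the alcohol attacks the unhindered angeloyl carbonyl, and because no nucleophilic catalyst is used the (Z)-alkene should not isomerize to the tiglate.

Step 12
Reactants: 18 2α-(tert-butyldimethylsilyloxy)-11,12,13-trinor-10αH-eremophil-7-en-9α-yl angelate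
Product: 19 2α-hydroxy-11,12,13-trinor-10αH-eremophil-7-en-9α-yl angelate
Conditions: HF·pyridine, pyridine/THF, 0 °C to rt
Reagents that add atoms: none
Why: Fluoride-driven cleavage of the silyl ether in buffered HF·pyridine leaves the allylic ester and the alkenes untouched.

Step 13
Reactants: 19 2α-hydroxy-11,12,13-trinor-10αH-eremophil-7-en-9α-yl angelate
Product: 20 2α-acetoxy-11,12,13-trinor-10αH-eremophil-7-en-9α-yl angelate
Conditions: Ac2O, pyridine, DMAP (cat.), CH2Cl2, rt
Reagents that add atoms: acetic anhydride, CC(=O)OC(C)=O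
Why: DMAP-catalysed acylation of the only free hydroxyl group gives the 2α-acetate.

Step 14
Reactants: 20 2α-acetoxy-11,12,13-trinor-10αH-eremophil-7-en-9α-yl angelate
Product: 21 2α-acetoxy-7α,8α-epoxy-11,12,13-trinor-10αH-eremophilan-9α-yl angelate
Conditions: m-CPBA, NaHCO3, CH2Cl2, 0 °C to rt
Reagents that add atoms: m-chloroperoxybenzoic acid, OOC(=O)c1cccc(Cl)c1
Why: Prilezhaev epoxidation: the peracid attacks the electron-richer disubstituted ring alkene (the angelate alkene is conjugated and slow) from the α-face, opposite to the axial C5 methyl that screens the β-face of C7, which sets the 7α,8α-epoxide.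

Step 15
Reactants: 21 2α-acetoxy-7α,8α-epoxy-11,12,13-trinor-10αH-eremophilan-9α-yl angelate
Product: 22 2α-acetoxy-9α-angeloyloxy-10αH-eremophil-11-en-8α-ol (CNP0217919.1)
Conditions: CH2=C(CH3)MgBr (4 equiv), CuBr·SMe2 (2 equiv), THF, −40 °C; then 21, BF3·OEt2, −78 to −30 °C; aq. NH4Cl
Reagents that add atoms: bromomagnesium diisopropenylcuprate, C=C(C)[Cu-]C(C)=C.[Mg+]Br (made from isopropenylmagnesium bromide, C=C(C)[Mg]Br, and CuBr·SMe2)
Why: Organocopper opening of the epoxide follows the Fürst–Plattner rule, that is trans-diaxial attack at C7 from the β-face (attack at C8 would need a twist-boat and is slowed by the neighbouring acyloxy group), which installs the axial 7β-isopropenyl group with inversion and leaves the epoxide oxygen as the axial 8α-hydroxyl, while organocopper reagents at low temperature should not attack the two esters.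

**Compound list**

1 | (S)-(+)-carvone | CC1=CC[C@@H](CC1=O)C(C)=C | starting material
2 | (5S)-5-(1-hydroperoxy-1-methoxyethyl)-2-methylcyclohex-2-en-1-one (both epimers at the peroxy carbon) | CC1=CC[C@@H](CC1=O)C(C)(OC)OO | intermediate
3 | (5S)-5-acetoxy-2-methylcyclohex-2-en-1-one | CC1=CC[C@@H](CC1=O)OC(C)=O | intermediate
4 | (5S)-5-hydroxy-2-methylcyclohex-2-en-1-one | CC1=CC[C@@H](CC1=O)O | intermediate
5 | (5S)-5-(tert-butyldimethylsilyloxy)-2-methylcyclohex-2-en-1-one | CC1=CC[C@@H](CC1=O)O[Si](C)(C)C(C)(C)C | intermediate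
6 | lithium (3S,5S)-5-(tert-butyldimethylsilyloxy)-2,3-dimethylcyclohex-1-en-1-olate (methyl trans to silyloxy) | [Li+].[O-]C1=C(C)[C@@H](C)C[C@H](O[Si](C)(C)C(C)(C)C)C1 | intermediate
7 | (3S,5S)-5-(tert-butyldimethylsilyloxy)-2,3-dimethylcyclohex-1-en-1-yl trifluoromethanesulfonate | FC(F)(F)S(=O)(=O)OC1=C(C)[C@@H](C)C[C@H](O[Si](C)(C)C(C)(C)C)C1 | intermediate
8 | 2-[(3S,5S)-5-(tert-butyldimethylsilyloxy)-2,3-dimethylcyclohex-1-en-1-yl]-N-methoxy-N-methylacetamide | CON(C)C(=O)CC1=C(C)[C@@H](C)C[C@H](O[Si](C)(C)C(C)(C)C)C1 | intermediate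
9 | 1-[(3S,5S)-5-(tert-butyldimethylsilyloxy)-2,3-dimethylcyclohex-1-en-1-yl]but-3-en-2-one | C=CC(=O)CC1=C(C)[C@@H](C)C[C@H](O[Si](C)(C)C(C)(C)C)C1 | intermediate
10 | lithium (1E)-1-[(3S,5S)-5-(tert-butyldimethylsilyloxy)-2,3-dimethylcyclohex-1-en-1-yl]buta-1,3-dien-2-olate | [Li+].[O-]/C(C=C)=C/C1=C(C)[C@@H](C)C[C@H](O[Si](C)(C)C(C)(C)C)C1 | intermediate
11 | lithium 2α-(tert-butyldimethylsilyloxy)-11,12,13-trinoreremophila-7,9-dien-8-olate (4β,5β-dimethyl) | [Li+].[O-]C1=CC[C@]2(C)[C@@H](C)C[C@H](O[Si](C)(C)C(C)(C)C)CC2=C1 | intermediate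
12 | 2α-(tert-butyldimethylsilyloxy)-11,12,13-trinoreremophil-9-en-8-one (4β,5β-dimethyl) | O=C1CC[C@]2(C)[C@@H](C)C[C@H](O[Si](C)(C)C(C)(C)C)CC2=C1 | intermediate
13 | lithium 2α-(tert-butyldimethylsilyloxy)-11,12,13-trinor-10αH-eremophil-8-en-8-olate (trans-fused) | [Li+].[O-]C1=C[C@@H]2C[C@@H](O[Si](C)(C)C(C)(C)C)C[C@H](C)[C@@]2(C)CC1 | intermediate
14 | 2α-(tert-butyldimethylsilyloxy)-9α-hydroxy-11,12,13-trinor-10αH-eremophilan-8-one | O=C1CC[C@]2(C)[C@@H](C)C[C@H](O[Si](C)(C)C(C)(C)C)C[C@H]2[C@@H]1O | intermediate
15 | 2,4,6-triisopropylbenzenesulfonylhydrazone of 14 (sulfonamide nitrogen anti to C9) | CC(C)c1cc(C(C)C)c(S(=O)(=O)N/N=C2\CC[C@]3(C)[C@@H](C)C[C@H](O[Si](C)(C)C(C)(C)C)C[C@H]3[C@@H]2O)c(C(C)C)c1 | intermediate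
16 | 8-lithio-2α-(tert-butyldimethylsilyloxy)-11,12,13-trinor-10αH-eremophil-7-en-9α-ol lithium alkoxide | [Li]C1=CC[C@]2(C)[C@@H](C)C[C@H](O[Si](C)(C)C(C)(C)C)C[C@H]2[C@@H]1O[Li] | intermediate
17 | 2α-(tert-butyldimethylsilyloxy)-11,12,13-trinor-10αH-eremophil-7-en-9α-ol | C1=CC[C@]2(C)[C@@H](C)C[C@H](O[Si](C)(C)C(C)(C)C)C[C@H]2[C@@H]1O | intermediate
18 | 2α-(tert-butyldimethylsilyloxy)-11,12,13-trinor-10αH-eremophil-7-en-9α-yl angelate | C1=CC[C@]2(C)[C@@H](C)C[C@H](O[Si](C)(C)C(C)(C)C)C[C@H]2[C@@H]1OC(=O)/C(C)=C\C | intermediate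
19 | 2α-hydroxy-11,12,13-trinor-10αH-eremophil-7-en-9α-yl angelate | C1=CC[C@]2(C)[C@@H](C)C[C@H](O)C[C@H]2[C@@H]1OC(=O)/C(C)=C\C | intermediate
20 | 2α-acetoxy-11,12,13-trinor-10αH-eremophil-7-en-9α-yl angelate | C1=CC[C@]2(C)[C@@H](C)C[C@H](OC(C)=O)C[C@H]2[C@@H]1OC(=O)/C(C)=C\C | intermediate
21 | 2α-acetoxy-7α,8α-epoxy-11,12,13-trinor-10αH-eremophilan-9α-yl angelate | O1[C@@H]2C[C@]3(C)[C@@H](C)C[C@H](OC(C)=O)C[C@H]3[C@H](OC(=O)/C(C)=C\C)[C@H]12 | intermediate
22 | 2α-acetoxy-9α-angeloyloxy-10αH-eremophil-11-en-8α-ol (7β-isopropenyl, 4β,5β-dimethyl; CNP0217919.1) | C=C(C)[C@H]1C[C@]2(C)[C@@H](C)C[C@H](OC(C)=O)C[C@H]2[C@H](OC(=O)/C(C)=C\C)[C@@H]1O | target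

**Step count and risks**

Total step count: 15. Longest linear sequence: 15 steps (one linear sequence from (S)-carvone).

Steps most likely to fail:

1. Step 7 (bears the label Proposed new method). The trienolate may be consumed by a [1,7]-hydrogen shift from the C5 methyl or by Michael oligomerization of the vinyl ketone with its own enolate before it cyclizes, or it may form with the enolate geometry that cannot bring C6 to C5. The fallback is a Robinson-type annulation by known chemistry, in which the C5–C6 bond is made intermolecularly and ring B is closed by aldol condensation. It sets out from 5. Conjugate addition of Me2CuLi and trapping of the enolate with Me3SiCl/Et3N should give the trimethylsilyl enol ether F1. Mukaiyama–Michael addition of F1 to methyl vinyl ketone (BF3·OEt2, CH2Cl2, −78 °C), anti to the C4 methyl, should give the 1,5-diketone F2. Aldol condensation under mild amine–acid conditions (pyrrolidine, AcOH, toluene, heat, chosen to spare the β-silyloxy ketone) should then close ring B, and the route is rejoined at 12.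

2. Step 15. The slow axial attack at C7, syn to the C5 methyl, may be overtaken by transfer of the angeloyl group from O9 to the new O8 alkoxide, by addition of the organometallic to the esters, or by Lewis-acid-induced rearrangement of the epoxide. The fallback opens the epoxide before any ester is present. It sets out from 17. Hydroxyl-directed epoxidation (VO(acac)2, t-BuOOH, CH2Cl2) should give the α-epoxy alcohol F3. Copper-catalysed Grignard opening (CH2=C(CH3)MgBr, CuI cat., THF, −20 °C) should give the diol F4. Yamaguchi esterification with angelic acid should acylate the equatorial 9α-hydroxyl in preference to the hindered axial 8α-hydroxyl and give the monoester F5. HF·pyridine should give the diol F6, and acetylation of the less hindered C2 hydroxyl (Ac2O, pyridine, 0 °C) should lead back to the route at 22.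

3. Step 6. The Grignard reagent may enolize the acidic C9 methylene in place of adding to the amide, and the vinyl ketone may be lost on isolation through conjugate addition of the released N,O-dimethylhydroxylamine or through oligomerization. The fallback replaces the acyl substitution by reduction, addition and oxidation. It sets out from 8. DIBAL-H (THF, −78 °C) should give the aldehyde F7. Addition of CH2=CHMgBr in the presence of CeCl3 should give the allylic alcohol F8. Dess–Martin oxidation under buffered conditions should give the vinyl ketone, and the route is rejoined at 9, which is used at once.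

Further compounds
F1 | step 7 | (3S,5S)-5-(tert-butyldimethylsilyloxy)-2,3-dimethyl-1-(trimethylsilyloxy)cyclohex-1-ene | C[Si](C)(C)OC1=C(C)[C@@H](C)C[C@H](O[Si](C)(C)C(C)(C)C)C1
F2 | step 7 | 5-(tert-butyldimethylsilyloxy)-2,3-dimethyl-2-(3-oxobutyl)cyclohexan-1-one (methyls cis, silyloxy trans to the C4 methyl; C5 as in 12) | CC(=O)CC[C@]1(C)[C@@H](C)C[C@H](O[Si](C)(C)C(C)(C)C)CC1=O
F3 | step 15 | 2α-(tert-butyldimethylsilyloxy)-7α,8α-epoxy-11,12,13-trinor-10αH-eremophilan-9α-ol | O1[C@@H]2C[C@]3(C)[C@@H](C)C[C@H](O[Si](C)(C)C(C)(C)C)C[C@H]3[C@H](O)[C@H]12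
F4 | step 15 | 2α-(tert-butyldimethylsilyloxy)-10αH-eremophil-11-ene-8α,9α-diol | C=C(C)[C@H]1C[C@]2(C)[C@@H](C)C[C@H](O[Si](C)(C)C(C)(C)C)C[C@H]2[C@H](O)[C@@H]1O
F5 | step 15 | 2α-(tert-butyldimethylsilyloxy)-8α-hydroxy-10αH-eremophil-11-en-9α-yl angelate | C=C(C)[C@H]1C[C@]2(C)[C@@H](C)C[C@H](O[Si](C)(C)C(C)(C)C)C[C@H]2[C@H](OC(=O)/C(C)=C\C)[C@@H]1O
F6 | step 15 | 2α,8α-dihydroxy-10αH-eremophil-11-en-9α-yl angelate | C=C(C)[C@H]1C[C@]2(C)[C@@H](C)C[C@H](O)C[C@H]2[C@H](OC(=O)/C(C)=C\C)[C@@H]1O
F7 | step 6 | 2-[(3S,5S)-5-(tert-butyldimethylsilyloxy)-2,3-dimethylcyclohex-1-en-1-yl]acetaldehyde | O=CCC1=C(C)[C@@H](C)C[C@H](O[Si](C)(C)C(C)(C)C)C1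
F8 | step 6 | 1-[(3S,5S)-5-(tert-butyldimethylsilyloxy)-2,3-dimethylcyclohex-1-en-1-yl]but-3-en-2-ol (both carbinol epimers) | C=CC(O)CC1=C(C)[C@@H](C)C[C@H](O[Si](C)(C)C(C)(C)C)C1
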